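**Plan**
- Retrosynthesis: ring C is cut at C4–C4a (Friedel–Crafts acylation) and at O1–C2 (Mitsunobu etherification). The piperidine is cut at N1'–C2'. The C6–C2' bond goes back to acylation of a ring A aryllithium by N-Boc-valerolactam.
- Forward: phloroglucinol (ring A) is differentiated, lithiated and acylated to attach the five-carbon amino chain. The piperidine closes next and ring C closes last.
- Enabling feature: piperidine C2' is a benzylic carbon on C6 of ring A, flanked by the C5 and C7 phenol oxygens. A C2' carbinol with one free ortho phenol therefore ionises to a planar ortho-quinone methide, to which the tethered carbamate nitrogen can add.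
- Stereochemistry: C2' (R) comes from chiral phosphoric acid control of that addition, starting from the racemic carbinol. C2 (S) comes from ethyl (R)-3-hydroxy-3-phenylpropanoate with Mitsunobu inversion.

Key step: step 6

Assumption: the sense of induction of the phosphoric acid in step 6 cannot be predicted with confidence. TRIP, 3,3'-bis(2,4,6-triisopropylphenyl)-1,1'-binaphthyl-2,2'-diyl hydrogen phosphate, is used as whichever enantiomer gives the configuration drawn.

**Step 1**
Reactants: 1 phloroglucinol
Product: 2 3,5-bis(methoxymethoxy)phenol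
Conditions: MOMCl (2 equiv), i-Pr2NEt, DMF/CH2Cl2, 0 °C → rt; chromatography
Reagents that add atoms: chloromethyl methyl ether, COCCl
Why: Williamson-type O-alkylation; the hard electrophile MOMCl reacts at oxygen and not at carbon of phloroglucinol, so two equivalents should give the bis-ether as the main component of a statistical mixture from which it is separated.

**Step 2**
Reactants: 2 3,5-bis(methoxymethoxy)phenol
Product: 3 1-(benzyloxy)-3,5-bis(methoxymethoxy)benzene
Conditions: BnBr, K2CO3, DMF, rt
Reagents that add atoms: benzyl bromide, BrCc1ccccc1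
Why: Williamson etherification of the one remaining phenol; with the other two oxygens capped, O-benzylation should be clean.

**Step 3**
Reactants: 3 1-(benzyloxy)-3,5-bis(methoxymethoxy)benzene; 4 tert-butyl 2-oxopiperidine-1-carboxylate
Product: 6 tert-butyl N-{5-[4-(benzyloxy)-2,6-bis(methoxymethoxy)phenyl]-5-oxopentyl}carbamate, via aryllithium 5 (not isolated)
Conditions: n-BuLi, THF, 0 °C; then 4, –78 → –20 °C; aq NH4Cl
Reagents that add atoms: none
Why: Directed ortho-metalation at the ring carbon between the two OMOM groups (cooperative lithium coordination; n-BuLi at 0 °C should leave the benzylic CH2 of the OBn group alone), then acylation of 5 by the imide-like lactam carbonyl of 4, whose tetrahedral adduct opens to the carbamate anion and leaves a doubly ortho-substituted ketone that resists a second addition.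

**Step 4**
Reactants: 6 tert-butyl N-{5-[4-(benzyloxy)-2,6-bis(methoxymethoxy)phenyl]-5-oxopentyl}carbamate
Product: 7 tert-butyl N-{5-[4-(benzyloxy)-2-hydroxy-6-(methoxymethoxy)phenyl]-5-oxopentyl}carbamate
Conditions: HCl (0.1 M, from AcCl), MeOH/CH2Cl2, 0 °C → rt, stopped at mono-cleavage
Reagents that add atoms: none
Why: Acid-catalysed acetal methanolysis that should stop after one MOM group: the ortho carbonyl assists the first cleavage, the freed phenol then ties up that carbonyl in a hydrogen bond so the second MOM ether behaves as an ordinary aryl acetal, and the dilute acid should leave the Boc group intact.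

**Step 5**
Reactants: 7 tert-butyl N-{5-[4-(benzyloxy)-2-hydroxy-6-(methoxymethoxy)phenyl]-5-oxopentyl}carbamate
Product: 8 racemic tert-butyl N-{5-[4-(benzyloxy)-2-hydroxy-6-(methoxymethoxy)phenyl]-5-hydroxypentyl}carbamate
Conditions: NaBH4, THF/MeOH, 0 °C; pH 7 phosphate buffer; crude used directly
Reagents that add atoms: none
Why: Hydride reduction of the aryl ketone with NaBH4; no stereocontrol is wanted because the carbinol centre is erased in step 6, and the cold, buffered work-up without chromatography is meant to keep the electron-rich ortho-hydroxybenzylic alcohol from ionising early.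

**Step 6**
Reactants: 8 racemic tert-butyl N-{5-[4-(benzyloxy)-2-hydroxy-6-(methoxymethoxy)phenyl]-5-hydroxypentyl}carbamate
Product: 10 tert-butyl (R)-2-[4-(benzyloxy)-2-hydroxy-6-(methoxymethoxy)phenyl]piperidine-1-carboxylate, via ortho-quinone methide 9 (not isolated)
Conditions: TRIP (10 mol%) of the handedness that delivers (R)-10, 5 Å MS, toluene (0.02 M), –30 → 0 °C
Reagents that add atoms: none
Why: Proposed new method: the phosphoric acid protonates the benzylic hydroxyl of 8 while the ortho phenol expels water, giving the planar ortho-quinone methide 9 held by a hydrogen bond from P–OH to its carbonyl oxygen; the phosphoryl oxygen binds the carbamate N–H and guides nitrogen onto one face of the exocyclic methide carbon, which restores the arene. The closest known reaction type is the chiral phosphoric acid catalysed enantioselective conjugate addition of external nucleophiles to ortho-quinone methides formed in situ from ortho-hydroxybenzylic alcohols; a tethered carbamate nitrogen has not been used in this way. The piperidine closes in the 6-exo-trig mode by N1'–C2' bond formation, the attacked alkene carbon lying inside the new ring and its ring A partner outside. C2' is set by catalyst-controlled face selection on 9, and because both enantiomers of 8 (and any water re-adduct or ortho-hydroxystyrene tautomer, which the acid can re-protonate) pass through the same achiral intermediate, the racemate should converge on the (R) piperidine. The step needs the catalysed closure to outrun racemic closure and needs N- rather than O-attack: the Boc carbamate is too weak a nucleophile to add without general-base help from the phosphate, the OMOM group on the other ortho carbon should force the side chain to the carbonyl side of 9 (one alkene geometry, written as Z) and the benzyl ether blocks a para-quinone methide, while O-attack would need an eight-membered ring.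

**Step 7**
Reactants: 10 tert-butyl (R)-2-[4-(benzyloxy)-2-hydroxy-6-(methoxymethoxy)phenyl]piperidine-1-carboxylate
Product: 11 tert-butyl (R)-2-[4-(benzyloxy)-2,6-bis(methoxymethoxy)phenyl]piperidine-1-carboxylate
Conditions: MOMCl, i-Pr2NEt, CH2Cl2, 0 °C → rt
Reagents that add atoms: chloromethyl methyl ether, COCCl
Why: O-alkylation of the hindered phenol with MOMCl under a weak amine base, which avoids a free phenoxide that could expel the carbamate nitrogen (retro-aza-Michael) and racemise C2', and is placed before the Boc reduction so that no tertiary amine is present to be quaternised by MOMCl.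

**Step 8**
Reactants: 11 tert-butyl (R)-2-[4-(benzyloxy)-2,6-bis(methoxymethoxy)phenyl]piperidine-1-carboxylate
Product: 12 (R)-2-[4-(benzyloxy)-2,6-bis(methoxymethoxy)phenyl]-1-methylpiperidine
Conditions: LiAlH4, THF, reflux; aq NaOH work-up
Reagents that add atoms: none
Why: LiAlH4 reduction of a carbamate to an N-methyl amine (through the formamide and the exocyclic iminium ion) with loss of tert-butoxide; the benzyl and MOM ethers are inert and C2' is not touched.

**Step 9**
Reactants: 12 (R)-2-[4-(benzyloxy)-2,6-bis(methoxymethoxy)phenyl]-1-methylpiperidine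
Product: 13 3,5-bis(methoxymethoxy)-4-[(R)-1-methylpiperidin-2-yl]phenol
Conditions: H2 (1 atm), Pd/C, MeOH/EtOAc, rt
Reagents that add atoms: none
Why: Catalytic hydrogenolysis of the aryl benzyl ether over Pd/C under neutral conditions; MOM acetals are stable and the hindered ring C2'–N bond should not be cleaved at one atmosphere.

**Step 10**
Reactants: 13 3,5-bis(methoxymethoxy)-4-[(R)-1-methylpiperidin-2-yl]phenol; 14 ethyl (R)-3-hydroxy-3-phenylpropanoate
Product: 15 ethyl (S)-3-{3,5-bis(methoxymethoxy)-4-[(R)-1-methylpiperidin-2-yl]phenoxy}-3-phenylpropanoate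
Conditions: PPh3, DIAD, toluene, 0 °C → rt
Reagents that add atoms: none
Why: Mitsunobu etherification: the phenol displaces the alkoxyphosphonium ion of 14 in an SN2 reaction with inversion at the benzylic carbon and thereby sets C2 as (S); the tertiary amine and the acetals are spectators.

**Step 11**
Reactants: 15 ethyl (S)-3-{3,5-bis(methoxymethoxy)-4-[(R)-1-methylpiperidin-2-yl]phenoxy}-3-phenylpropanoate
Product: 16 (S)-3-{3,5-bis(methoxymethoxy)-4-[(R)-1-methylpiperidin-2-yl]phenoxy}-3-phenylpropanoic acid
Conditions: LiOH, THF/MeOH/H2O, 0 °C → rt; 1 M HCl to pH 6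
Reagents that add atoms: lithium hydroxide, [Li+].[OH-]
Why: Ester saponification by acyl substitution, run cold so that it outpaces E1cB loss of the aryloxide; once formed, the carboxylate no longer eliminates and neither stereocentre is touched.

**Step 12**
Reactants: 16 (S)-3-{3,5-bis(methoxymethoxy)-4-[(R)-1-methylpiperidin-2-yl]phenoxy}-3-phenylpropanoic acid
Product: 19 (S)-5,7-dihydroxy-6-[(R)-1-methylpiperidin-2-yl]-2-phenylchroman-4-one, via mixed trifluoroacetic anhydride 17 (not isolated), via bis-MOM flavanone 18 (not isolated)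
Conditions: (CF3CO)2O, CH2Cl2, –20 → 0 °C; evaporate; 3 M HCl in MeOH, rt; NaHCO3 to pH 7–8
Reagents that add atoms: none
Why: Intramolecular Friedel–Crafts acylation through the mixed anhydride 17 at a ring A carbon ortho to the ether oxygen (both such positions are equivalent by rotation about the aryl–C2' bond), which is activated by three oxygen substituents and closes the six-membered ring C under mild acid, followed by acid methanolysis of both MOM acetals in which methanol traps formaldehyde as dimethoxymethane; no bond to C2 or C2' is broken and the temperature is kept low to avoid ionisation at either benzylic centre.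

**Compound list**
1 | phloroglucinol (benzene-1,3,5-triol) | Oc1cc(O)cc(O)c1 | starting material
2 | 3,5-bis(methoxymethoxy)phenol | COCOc1cc(O)cc(OCOC)c1 | intermediate
3 | 1-(benzyloxy)-3,5-bis(methoxymethoxy)benzene | COCOc1cc(OCc2ccccc2)cc(OCOC)c1 | intermediate
4 | tert-butyl 2-oxopiperidine-1-carboxylate | O=C1CCCCN1C(=O)OC(C)(C)C | starting material
5 | [4-(benzyloxy)-2,6-bis(methoxymethoxy)phenyl]lithium | [Li]c1c(OCOC)cc(OCc2ccccc2)cc1OCOC | intermediate
6 | tert-butyl N-{5-[4-(benzyloxy)-2,6-bis(methoxymethoxy)phenyl]-5-oxopentyl}carbamate | CC(C)(C)OC(=O)NCCCCC(=O)c1c(OCOC)cc(OCc2ccccc2)cc1OCOC | intermediate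
7 | tert-butyl N-{5-[4-(benzyloxy)-2-hydroxy-6-(methoxymethoxy)phenyl]-5-oxopentyl}carbamate | CC(C)(C)OC(=O)NCCCCC(=O)c1c(O)cc(OCc2ccccc2)cc1OCOC | intermediate
8 | racemic tert-butyl N-{5-[4-(benzyloxy)-2-hydroxy-6-(methoxymethoxy)phenyl]-5-hydroxypentyl}carbamate | CC(C)(C)OC(=O)NCCCCC(O)c1c(O)cc(OCc2ccccc2)cc1OCOC | intermediate
9 | tert-butyl N-{(5Z)-5-[4-(benzyloxy)-2-(methoxymethoxy)-6-oxocyclohexa-2,4-dien-1-ylidene]pentyl}carbamate (ortho-quinone methide) | CC(C)(C)OC(=O)NCCCC/C=C1\C(=O)C=C(OCc2ccccc2)C=C1OCOC | intermediate
10 | tert-butyl (R)-2-[4-(benzyloxy)-2-hydroxy-6-(methoxymethoxy)phenyl]piperidine-1-carboxylate | CC(C)(C)OC(=O)N1CCCC[C@@H]1c1c(O)cc(OCc2ccccc2)cc1OCOC | intermediate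
11 | tert-butyl (R)-2-[4-(benzyloxy)-2,6-bis(methoxymethoxy)phenyl]piperidine-1-carboxylate | CC(C)(C)OC(=O)N1CCCC[C@@H]1c1c(OCOC)cc(OCc2ccccc2)cc1OCOC | intermediate
12 | (R)-2-[4-(benzyloxy)-2,6-bis(methoxymethoxy)phenyl]-1-methylpiperidine | CN1CCCC[C@@H]1c1c(OCOC)cc(OCc2ccccc2)cc1OCOC | intermediate
13 | 3,5-bis(methoxymethoxy)-4-[(R)-1-methylpiperidin-2-yl]phenol | CN1CCCC[C@@H]1c1c(OCOC)cc(O)cc1OCOC | intermediate
14 | ethyl (R)-3-hydroxy-3-phenylpropanoate | CCOC(=O)C[C@@H](O)c1ccccc1 | starting material
15 | ethyl (S)-3-{3,5-bis(methoxymethoxy)-4-[(R)-1-methylpiperidin-2-yl]phenoxy}-3-phenylpropanoate | CN1CCCC[C@@H]1c1c(OCOC)cc(O[C@@H](CC(=O)OCC)c2ccccc2)cc1OCOC | intermediate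
16 | (S)-3-{3,5-bis(methoxymethoxy)-4-[(R)-1-methylpiperidin-2-yl]phenoxy}-3-phenylpropanoic acid | CN1CCCC[C@@H]1c1c(OCOC)cc(O[C@@H](CC(=O)O)c2ccccc2)cc1OCOC | intermediate
17 | (S)-3-{3,5-bis(methoxymethoxy)-4-[(R)-1-methylpiperidin-2-yl]phenoxy}-3-phenylpropanoic trifluoroacetic anhydride | CN1CCCC[C@@H]1c1c(OCOC)cc(O[C@@H](CC(=O)OC(=O)C(F)(F)F)c2ccccc2)cc1OCOC | intermediate
18 | (S)-5,7-bis(methoxymethoxy)-6-[(R)-1-methylpiperidin-2-yl]-2-phenylchroman-4-one | CN1CCCC[C@@H]1c1c(OCOC)cc2c(c1OCOC)C(=O)C[C@@H](c1ccccc1)O2 | intermediate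
19 | (S)-5,7-dihydroxy-6-[(R)-1-methylpiperidin-2-yl]-2-phenylchroman-4-one | CN1CCCC[C@@H]1c1c(O)cc2c(c1O)C(=O)C[C@@H](c1ccccc1)O2 | target

**Totals**
Total step count: 12. Longest linear sequence: 12 steps (1 → 19).

**Steps most likely to fail**

Step 6. The risk is loss of face control: the very electron-rich quinone methide may close without the catalyst, or product 10 may re-ionise under the acid and drift toward the racemate. The fallback uses known sulfinyl-imine auxiliary chemistry and sets out from arene 3. Arene 3 is lithiated to 5 as in step 3 and transmetalated with MgBr2·OEt2 to [4-(benzyloxy)-2,6-bis(methoxymethoxy)phenyl]magnesium bromide F2. This is added in toluene at –78 °C to (R)-N-(5-chloropentylidene)-2-methylpropane-2-sulfinamide F1, prepared from commercial 5-chloropentanal and (R)-2-methylpropane-2-sulfinamide with CuSO4 in CH2Cl2. The chelated chair transition state of such additions should give (R)-N-{(R)-1-[4-(benzyloxy)-2,6-bis(methoxymethoxy)phenyl]-5-chloropentyl}-2-methylpropane-2-sulfinamide F3. KN(SiMe3)2 in THF closes the ring by N-alkylation to (R)-2-[4-(benzyloxy)-2,6-bis(methoxymethoxy)phenyl]-1-[(R)-tert-butylsulfinyl]piperidine F4. Brief HCl in MeOH at 0 °C removes the sulfinyl group to give (R)-2-[4-(benzyloxy)-2,6-bis(methoxymethoxy)phenyl]piperidine F5. Reductive methylation with aqueous CH2O and NaBH(OAc)3 returns to the route at 12.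

Step 12. The risk is early acidolysis of the MOM groups followed by O-trifluoroacetylation that deactivates ring A, or C-trifluoroacetylation of ring A by the free anhydride. The fallback replaces the acylium-type electrophile by a nitrilium ion and sets out from phenol 13. Mitsunobu etherification with commercial (R)-3-hydroxy-3-phenylpropanenitrile (PPh3, DIAD) should give (S)-3-{3,5-bis(methoxymethoxy)-4-[(R)-1-methylpiperidin-2-yl]phenoxy}-3-phenylpropanenitrile F6. HCl in MeOH at rt removes both MOM groups to give (S)-3-{3,5-dihydroxy-4-[(R)-1-methylpiperidin-2-yl]phenoxy}-3-phenylpropanenitrile F7. An intramolecular Houben–Hoesch reaction (dry HCl, ZnCl2, Et2O/EtOAc, 0 °C), the classical acylation of free phloroglucinol-type rings, closes ring C as the hydrochloride of (S)-5,7-dihydroxy-6-[(R)-1-methylpiperidin-2-yl]-2-phenylchroman-4-imine F8. Gentle warming in water hydrolyses the iminium salt and comes back to the route at target 19.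

Step 5. The risk is over-reduction: the borate of the ortho-hydroxybenzylic alcohol may ionise in the flask and the quinone methide may capture hydride, or the carbinol may cyclise racemically during work-up. The fallback masks the phenol during the reduction and sets out from ketone 7. Silylation (TBSCl, imidazole, DMF) gives tert-butyl N-{5-[4-(benzyloxy)-2-(tert-butyldimethylsilyloxy)-6-(methoxymethoxy)phenyl]-5-oxopentyl}carbamate F9. Without a free ortho oxygen, LiBH4 in THF at 0 °C should stop at racemic tert-butyl N-{5-[4-(benzyloxy)-2-(tert-butyldimethylsilyloxy)-6-(methoxymethoxy)phenyl]-5-hydroxypentyl}carbamate F10; a silyl shift to the carbinol oxygen would be harmless. n-Bu4NF buffered with AcOH in THF at 0 °C then releases carbinol 8 under neutral conditions just before step 6.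

Further compounds
F1 | step 6 | (R)-N-(5-chloropentylidene)-2-methylpropane-2-sulfinamide | ClCCCC/C=N/[S@](=O)C(C)(C)C
F2 | step 6 | [4-(benzyloxy)-2,6-bis(methoxymethoxy)phenyl]magnesium bromide | Br[Mg]c1c(OCOC)cc(OCc2ccccc2)cc1OCOC
F3 | step 6 | (R)-N-{(R)-1-[4-(benzyloxy)-2,6-bis(methoxymethoxy)phenyl]-5-chloropentyl}-2-methylpropane-2-sulfinamide | ClCCCC[C@@H](N[S@](=O)C(C)(C)C)c1c(OCOC)cc(OCc2ccccc2)cc1OCOC
F4 | step 6 | (R)-2-[4-(benzyloxy)-2,6-bis(methoxymethoxy)phenyl]-1-[(R)-tert-butylsulfinyl]piperidine | CC(C)(C)[S@@](=O)N1CCCC[C@@H]1c1c(OCOC)cc(OCc2ccccc2)cc1OCOC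
F5 | step 6 | (R)-2-[4-(benzyloxy)-2,6-bis(methoxymethoxy)phenyl]piperidine | N1CCCC[C@@H]1c1c(OCOC)cc(OCc2ccccc2)cc1OCOC
F6 | step 12 | (S)-3-{3,5-bis(methoxymethoxy)-4-[(R)-1-methylpiperidin-2-yl]phenoxy}-3-phenylpropanenitrile | CN1CCCC[C@@H]1c1c(OCOC)cc(O[C@@H](CC#N)c2ccccc2)cc1OCOC
F7 | step 12 | (S)-3-{3,5-dihydroxy-4-[(R)-1-methylpiperidin-2-yl]phenoxy}-3-phenylpropanenitrile | CN1CCCC[C@@H]1c1c(O)cc(O[C@@H](CC#N)c2ccccc2)cc1O
F8 | step 12 | (S)-5,7-dihydroxy-6-[(R)-1-methylpiperidin-2-yl]-2-phenylchroman-4-imine (formed as its hydrochloride) | CN1CCCC[C@@H]1c1c(O)cc2c(c1O)C(=N)C[C@@H](c1ccccc1)O2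
F9 | step 5 | tert-butyl N-{5-[4-(benzyloxy)-2-(tert-butyldimethylsilyloxy)-6-(methoxymethoxy)phenyl]-5-oxopentyl}carbamate | CC(C)(C)OC(=O)NCCCCC(=O)c1c(O[Si](C)(C)C(C)(C)C)cc(OCc2ccccc2)cc1OCOC
F10 | step 5 | racemic tert-butyl N-{5-[4-(benzyloxy)-2-(tert-butyldimethylsilyloxy)-6-(methoxymethoxy)phenyl]-5-hydroxypentyl}carbamate | CC(C)(C)OC(=O)NCCCCC(O)c1c(O[Si](C)(C)C(C)(C)C)cc(OCc2ccccc2)cc1OCOC
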